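**Plan**

- Retrosynthesis: the pyranone O1–C2 bond is opened first (cyclodehydration retron), giving a 2-substituted 1,3-diketone. The oxepine bond C3–C1″ is cut next into a diketone enolate and an allylic methyl carbonate. The diketone is then split by a Claisen disconnection into an A-ring methyl ketone and a B-ring benzoate.
- Enabling feature: flavone C3 sits between C2 and the C4 carbonyl, so it is the nucleophilic mid-carbon of a latent 1,3-diketone. The oxepine bridge C1″H2–C2″(O-aryl)=C3″Me2 is an allyl unit oxygenated at its central carbon. The ring bond C3–C1″ therefore maps onto a stabilised enolate and a π-allylpalladium terminus.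
- Fragments: the A-ring ketone comes from 2,4-dihydroxy-6-methoxyacetophenone (chromenylation, O-prenylation, para-Claisen). The B-ring benzoate comes from 2-bromo-4,5-dimethoxyphenol (O–H insertion, Horner–Wadsworth–Emmons olefination of acetone, reduction, silylation, Br/Li exchange and acylation).
- Forward ring order: dimethylpyran ring (step 1), chain joined by Claisen condensation (step 9), oxepine ring by Pd allylation (step 12), pyranone ring last (step 13).
- Stereochemistry: the target has no stereocentre and no stereogenic double bond (both acyclic alkenes end in CMe2), so it is one achiral species and no step needs stereocontrol. Stereocentres in transient or early intermediates are racemic and are erased later.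

Key step: step 12

Remark: triethyl diazophosphonoacetate (step 4) is treated as a stock reagent; if it has to be made, diazo transfer to triethyl phosphonoacetate gives it in one operation. Flavone numbering is used for the core, and C1″/C2″/C3″ denote the CH2, C(OAr) and CMe2 carbons of the oxepine bridge.

**Route**

Step 1
Reactants: 1 1-(2,4-dihydroxy-6-methoxyphenyl)ethan-1-one
Product: 3 evodionol [1-(5-hydroxy-7-methoxy-2,2-dimethyl-2H-chromen-6-yl)ethan-1-one], via ortho-quinone methide 2 (not isolated)
Conditions: 3-methylbut-2-enal (2 equiv), pyridine, 120 °C, sealed tube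
Reagents that add atoms: 3-methylbut-2-enal, CC(C)=CC=O
Why: Amine-mediated chromenylation (Knoevenagel-type condensation, then oxa-6π electrocyclisation): the enal should condense at the ring carbon between the two hydroxyls to give 2, which closes through the unchelated 4-oxygen while the 2-OH stays hydrogen-bonded to the acetyl group.

Step 2
Reactants: 3 evodionol
Product: 4 1-[7-methoxy-2,2-dimethyl-5-(3-methylbut-2-en-1-yloxy)-2H-chromen-6-yl]ethan-1-one
Conditions: prenyl bromide (1.5 equiv), K2CO3, DMF, 50 °C
Reagents that add atoms: 1-bromo-3-methylbut-2-ene, CC(C)=CCBr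
Why: Williamson etherification of the only free hydroxyl with a primary allylic bromide; carbonate in DMF is basic enough to break the chelate, and O-alkylation is expected to dominate in this dipolar solvent.

Step 3
Reactants: 4 1-[7-methoxy-2,2-dimethyl-5-(3-methylbut-2-en-1-yloxy)-2H-chromen-6-yl]ethan-1-one
Product: 6 1-[5-hydroxy-7-methoxy-2,2-dimethyl-8-(3-methylbut-2-en-1-yl)-2H-chromen-6-yl]ethan-1-one, via ortho-dienone 5 (not isolated)
Conditions: PhNEt2, 190 °C, sealed tube, Ar
Reagents that add atoms: none
Why: para-Claisen (Claisen–Cope) rearrangement: both ortho positions are substituted, so dienone 5 cannot tautomerise and should pass the allyl group on by Cope rearrangement to the only free ring carbon (C8), where enolisation restores the chelated phenol with a normal prenyl group.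

Step 4
Reactants: 7 2-bromo-4,5-dimethoxyphenol
Product: 8 ethyl 2-(2-bromo-4,5-dimethoxyphenoxy)-2-(diethoxyphosphoryl)acetate (racemic)
Conditions: triethyl diazophosphonoacetate (1.2 equiv, slow addition), Rh2(OAc)4 (1 mol %), toluene, 80 °C
Reagents that add atoms: triethyl diazophosphonoacetate, CCOC(=O)C(=[N+]=[N-])P(=O)(OCC)OCC
Why: Rhodium-carbenoid O–H insertion into the phenol is much faster than attack on the arene or the C–Br bond and attaches the aryloxy group to the future enol-ether carbon.

Step 5
Reactants: 8 ethyl 2-(2-bromo-4,5-dimethoxyphenoxy)-2-(diethoxyphosphoryl)acetate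
Product: 9 ethyl 2-(2-bromo-4,5-dimethoxyphenoxy)-3-methylbut-2-enoate
Conditions: NaH (1.2 equiv), THF, 0 °C; acetone (5 equiv), 0 to 60 °C
Reagents that add atoms: acetone, CC(C)=O
Why: Horner–Wadsworth–Emmons olefination of acetone fixes the double bond between the aryloxy carbon and CMe2 without positional ambiguity, and the two identical methyl groups leave no E/Z question.

Step 6
Reactants: 9 ethyl 2-(2-bromo-4,5-dimethoxyphenoxy)-3-methylbut-2-enoate
Product: 10 2-(2-bromo-4,5-dimethoxyphenoxy)-3-methylbut-2-en-1-ol
Conditions: DIBAL-H (2.5 equiv), CH2Cl2, −78 to 0 °C; Rochelle salt work-up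
Reagents that add atoms: none
Why: DIBAL-H 1,2-reduction of the unsaturated ester gives the allylic alcohol; aryl bromide and aryl enol ether are inert to the hydride at low temperature.

Step 7
Reactants: 10 2-(2-bromo-4,5-dimethoxyphenoxy)-3-methylbut-2-en-1-ol
Product: 11 {[2-(2-bromo-4,5-dimethoxyphenoxy)-3-methylbut-2-en-1-yl]oxy}(tert-butyl)dimethylsilane
Conditions: TBSCl, imidazole, DMF, rt
Reagents that add atoms: tert-butyldimethylsilyl chloride, CC(C)(C)[Si](C)(C)Cl
Why: Standard silylation of a primary alcohol under non-acidic conditions masks the hydroxyl for the organolithium and enolate steps that follow.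

Step 8
Reactants: 11 {[2-(2-bromo-4,5-dimethoxyphenoxy)-3-methylbut-2-en-1-yl]oxy}(tert-butyl)dimethylsilane
Product: 13 methyl 2-[(1-{[tert-butyl(dimethyl)silyl]oxy}-3-methylbut-2-en-2-yl)oxy]-4,5-dimethoxybenzoate, via aryllithium 12 (not isolated)
Conditions: n-BuLi (1.05 equiv), THF, −78 °C; cannulated into ClCO2Me (3 equiv), THF, −78 °C
Reagents that add atoms: methyl chloroformate, COC(=O)Cl
Why: Bromine–lithium exchange at −78 °C outruns any deprotonation, and inverse addition of 12 to excess chloroformate should stop at the benzoate (halogen–metal exchange, then acylation).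

Step 9
Reactants: 6 1-[5-hydroxy-7-methoxy-2,2-dimethyl-8-(3-methylbut-2-en-1-yl)-2H-chromen-6-yl]ethan-1-one; 13 methyl 2-[(1-{[tert-butyl(dimethyl)silyl]oxy}-3-methylbut-2-en-2-yl)oxy]-4,5-dimethoxybenzoate
Product: 14 1-{2-[(1-{[tert-butyl(dimethyl)silyl]oxy}-3-methylbut-2-en-2-yl)oxy]-4,5-dimethoxyphenyl}-3-[5-hydroxy-7-methoxy-2,2-dimethyl-8-(3-methylbut-2-en-1-yl)-2H-chromen-6-yl]propane-1,3-dione
Conditions: LiHMDS (3.5 equiv), THF, −78 °C to rt, then 45 °C; AcOH quench
Reagents that add atoms: none
Why: Crossed Claisen condensation: the phenoxide–enolate dianion of 6 is acylated at carbon by the non-enolisable benzoate, and excess amide base pulls the equilibrium over by deprotonating the β-diketone.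

Step 10
Reactants: 14 silyl-protected diketone
Product: 15 1-{2-[(1-hydroxy-3-methylbut-2-en-2-yl)oxy]-4,5-dimethoxyphenyl}-3-[5-hydroxy-7-methoxy-2,2-dimethyl-8-(3-methylbut-2-en-1-yl)-2H-chromen-6-yl]propane-1,3-dione
Conditions: TBAF (1.2 equiv), AcOH (1.2 equiv), THF, 0 °C to rt
Reagents that add atoms: none
Why: Fluoride cleaves the primary silyl ether, and acetic acid buffering keeps both the β-diketone and the acid-labile aryl enol ether untouched.

Step 11
Reactants: 15 diketone allylic alcohol
Product: 16 2-{2-[3-(5-hydroxy-7-methoxy-2,2-dimethyl-8-(3-methylbut-2-en-1-yl)-2H-chromen-6-yl)-3-oxopropanoyl]-4,5-dimethoxyphenoxy}-3-methylbut-2-en-1-yl methyl carbonate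
Conditions: ClCO2Me (1.1 equiv), pyridine (3 equiv), CH2Cl2, −20 °C; brief NaHCO3/MeOH wash
Reagents that add atoms: methyl chloroformate, COC(=O)Cl
Why: Chemoselective acylation: with pyridine at low temperature the neutral primary alcohol should react far faster than the hydrogen-bonded phenol and enol, which pyridine does not deprotonate, and any enol carbonate is cleaved again by the methanolic bicarbonate wash.

Step 12
Reactants: 16 allylic methyl carbonate of the open 1,3-diketone
Product: 17 [5-hydroxy-7,8-dimethoxy-2-(propan-2-ylidene)-2,3-dihydro-1-benzoxepin-4-yl][5-hydroxy-7-methoxy-2,2-dimethyl-8-(3-methylbut-2-en-1-yl)-2H-chromen-6-yl]methanone (enol form of the 4-aroyl-1-benzoxepin-5-one)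
Conditions: Pd2(dba)3·CHCl3 (5 mol %), dppe (12 mol %), THF (0.005 M), 50 °C
Reagents that add atoms: none
Why: Oxidative addition of Pd(0) to the allylic carbonate, with loss of CO2, should give a cationic 2-aryloxy-η3-allylpalladium complex and methoxide, which deprotonates the β-diketone; the stabilised enolate carbon (the future C3) then attacks the CH2 terminus on the face opposite to palladium, forming C3–C1″ and releasing Pd(0). The closest known reaction type is the intramolecular Tsuji–Trost C-allylation of 1,3-dicarbonyl compounds with allyl electrophiles that carry a heteroatom on the central carbon. The oxepine ring closes by 7-exo-tet-type attack on the allyl terminus: because the tether is anchored at the central allyl carbon, the ring takes in C1″ and C2″ while the CMe2 carbon remains outside it as the isopropylidene group, and neither acid nor added base touches the enol ether. No stereocentre is created, since the new sp3 carbon is the enolisable centre of the diketone and the exocyclic alkene carries two identical methyl groups. The step needs C- rather than O-allylation and attack at CH2 rather than CMe2 (either terminus would give a seven-membered ring): the soft carbon nucleophile and the reversibility of O-allylation under palladium secure the first, the unhindered primary terminus (attack at CMe2 would join two fully substituted carbons) secures the second, and high dilution suppresses intermolecular allylation while the chelated A-ring phenol is too remote to compete.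

Step 13
Reactants: 17 4-aroyl-1-benzoxepin-5-one (enol form)
Product: 19 CNP0192589.0 (target), via hemiketal 18 (not isolated)
Conditions: NaOAc (3 equiv), AcOH, 70 °C
Reagents that add atoms: none
Why: Flavone cyclodehydration: the chelated A-ring phenol adds to the B-ring-side carbonyl to give 18, which loses water to the conjugated 4-pyranone; the acetate-buffered medium is the mild variant used for 3-allyl flavones with acid-sensitive side chains and should spare the aryl enol ether, the prenyl group and the chromene.

**Compound list**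

1 | 1-(2,4-dihydroxy-6-methoxyphenyl)ethan-1-one | COc1cc(O)cc(O)c1C(C)=O | starting material
2 | 4-acetyl-3-hydroxy-5-methoxy-2-(3-methylbut-2-en-1-ylidene)cyclohexa-3,5-dien-1-one (ortho-quinone methide, alkene geometry immaterial) | CC(=O)C1=C(O)C(=CC=C(C)C)C(=O)C=C1OC | intermediate
3 | evodionol, 1-(5-hydroxy-7-methoxy-2,2-dimethyl-2H-chromen-6-yl)ethan-1-one | CC(=O)c1c(O)c2C=CC(C)(C)Oc2cc1OC | intermediate
4 | 1-[7-methoxy-2,2-dimethyl-5-(3-methylbut-2-en-1-yloxy)-2H-chromen-6-yl]ethan-1-one | CC(=O)c1c(OCC=C(C)C)c2C=CC(C)(C)Oc2cc1OC | intermediate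
5 | 6-acetyl-7-methoxy-2,2-dimethyl-6-(2-methylbut-3-en-2-yl)-2H-chromen-5(6H)-one (racemic ortho-dienone) | CC(=O)C1(C(C)(C)C=C)C(=O)C2=C(OC(C)(C)C=C2)C=C1OC | intermediate
6 | 1-[5-hydroxy-7-methoxy-2,2-dimethyl-8-(3-methylbut-2-en-1-yl)-2H-chromen-6-yl]ethan-1-one | CC(=O)c1c(O)c2C=CC(C)(C)Oc2c(CC=C(C)C)c1OC | intermediate
7 | 2-bromo-4,5-dimethoxyphenol | COc1cc(O)c(Br)cc1OC | starting material
8 | ethyl 2-(2-bromo-4,5-dimethoxyphenoxy)-2-(diethoxyphosphoryl)acetate (racemic) | CCOC(=O)C(Oc1cc(OC)c(OC)cc1Br)P(=O)(OCC)OCC | intermediate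
9 | ethyl 2-(2-bromo-4,5-dimethoxyphenoxy)-3-methylbut-2-enoate | CCOC(=O)C(Oc1cc(OC)c(OC)cc1Br)=C(C)C | intermediate
10 | 2-(2-bromo-4,5-dimethoxyphenoxy)-3-methylbut-2-en-1-ol | OCC(Oc1cc(OC)c(OC)cc1Br)=C(C)C | intermediate
11 | {[2-(2-bromo-4,5-dimethoxyphenoxy)-3-methylbut-2-en-1-yl]oxy}(tert-butyl)dimethylsilane | CC(C)=C(CO[Si](C)(C)C(C)(C)C)Oc1cc(OC)c(OC)cc1Br | intermediate
12 | {2-[(1-{[tert-butyl(dimethyl)silyl]oxy}-3-methylbut-2-en-2-yl)oxy]-4,5-dimethoxyphenyl}lithium | [Li]c1cc(OC)c(OC)cc1OC(CO[Si](C)(C)C(C)(C)C)=C(C)C | intermediate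
13 | methyl 2-[(1-{[tert-butyl(dimethyl)silyl]oxy}-3-methylbut-2-en-2-yl)oxy]-4,5-dimethoxybenzoate | COC(=O)c1cc(OC)c(OC)cc1OC(CO[Si](C)(C)C(C)(C)C)=C(C)C | intermediate
14 | silyl-protected 1,3-diketone (drawn as diketone; mainly the chelated enol) | CC(C)=C(CO[Si](C)(C)C(C)(C)C)Oc1cc(OC)c(OC)cc1C(=O)CC(=O)c1c(O)c2C=CC(C)(C)Oc2c(CC=C(C)C)c1OC | intermediate
15 | 1,3-diketone with free allylic alcohol | CC(C)=C(CO)Oc1cc(OC)c(OC)cc1C(=O)CC(=O)c1c(O)c2C=CC(C)(C)Oc2c(CC=C(C)C)c1OC | intermediate
16 | open 1,3-diketone carrying the 2-aryloxyallyl methyl carbonate | COC(=O)OCC(=C(C)C)Oc1cc(OC)c(OC)cc1C(=O)CC(=O)c1c(O)c2C=CC(C)(C)Oc2c(CC=C(C)C)c1OC | intermediate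
17 | 4-aroyl-2-isopropylidene-7,8-dimethoxy-2,3-dihydro-1-benzoxepin-5-one, enol form | COc1cc2OC(=C(C)C)CC(C(=O)c3c(O)c4C=CC(C)(C)Oc4c(CC=C(C)C)c3OC)=C(O)c2cc1OC | intermediate
18 | ring-closed hemiketal of 17 (2-hydroxychroman-4-one fused to the oxepine; mixture of diastereomers) | COc1cc2c(cc1OC)C1(O)Oc3c4c(c(CC=C(C)C)c(OC)c3C(=O)C1CC(=C(C)C)O2)OC(C)(C)C=C4 | intermediate
19 | CNP0192589.0: 5-methoxy-6-prenyl chromone with a 2,2-dimethylpyran fused at C7(O)/C8, whose C3 is linked through CH2–C(=CMe2)–O to C2′ of the 4′,5′-dimethoxyphenyl ring on C2 (achiral) | COc1cc2c(cc1OC)-c1oc3c4c(c(CC=C(C)C)c(OC)c3c(=O)c1CC(=C(C)C)O2)OC(C)(C)C=C4 | target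

**Step count and risks**

Total: 13 steps. Longest linear sequence: 10 steps (7 to 19 through steps 4–13); the A-ring branch (steps 1–3) joins at step 9.

Step 12. The tetrasubstituted allylic carbonate may ionise slowly or the ring may close slowly, so that β-hydride loss from the π-allyl complex to a diene, O-allylation or intermolecular allylation takes over. The fallback sets out from 13 and 6 and rejoins at 17. Buffered fluoride desilylation of 13 should give methyl 2-[(1-hydroxy-3-methylbut-2-en-2-yl)oxy]-4,5-dimethoxybenzoate F1. Appel bromination (CBr4, PPh3) should then give methyl 2-[(1-bromo-3-methylbut-2-en-2-yl)oxy]-4,5-dimethoxybenzoate F2. C-alkylation of the dianion of 6 (LDA, THF, −78 °C) with the bromide should give the keto ester methyl 2-({6-[5-hydroxy-7-methoxy-2,2-dimethyl-8-(3-methylbut-2-en-1-yl)-2H-chromen-6-yl]-2-methyl-6-oxohex-2-en-3-yl}oxy)-4,5-dimethoxybenzoate F3. A Dieckmann-type intramolecular Claisen condensation (LiHMDS or NaH, THF) then closes the seven-membered ring between the ketone α-carbon and the benzoate carbonyl and delivers 17. The C3–C1″ bond is thus made by a plain enolate SN2 alkylation and the oxepine ring by acylation, without palladium.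

Step 13. Acid may move the exocyclic enol-ether double bond into the oxepine ring, or hydrolyse the enol ether, faster than the hemiketal dehydrates. The fallback sets out from 17 and rejoins at 19, under basic conditions throughout. Acetylation (Ac2O, pyridine, cat. DMAP, 0 °C to rt) should trap the ring-closed form as the 2-acetoxychroman-4-one (acetate of hemiketal 18) F4. DBU in toluene at 60 °C should then expel acetic acid by E1cB elimination, a ring closure of the Kostanecki–Robinson type. Acetyl groups that land on the phenol or the enol instead are expected to converge on the same chromone, because acyl transfer under DBU frees the phenoxide and an enol acetate is an equally good leaving group for its addition–elimination.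

Step 11. Chemoselectivity may be lost, with acylation of the diketone enol or the phenol alongside the alcohol; this would block the nucleophile of step 12. The fallback sets out from 11 and 6 and rejoins at 16, and installs the carbonate before the diketone and the free phenol exist. Bromine–lithium exchange of 11 followed by CO2 should give 2-[(1-{[tert-butyl(dimethyl)silyl]oxy}-3-methylbut-2-en-2-yl)oxy]-4,5-dimethoxybenzoic acid F5. Steglich esterification (EDC, DMAP) with phenol 6 should give the silyl-protected aryl ester F6. HF·pyridine desilylation should give the hydroxy aryl ester F7. Methyl chloroformate and pyridine should give the carbonate aryl ester F8, in which the alcohol was the only acylable group. A Baker–Venkataraman rearrangement (LiHMDS, THF, −78 to −20 °C; intramolecular O-to-C acyl shift, faster than attack of the enolate on the carbonate) then gives 16 directly. This sequence also serves if the direct Claisen condensation of step 9 is sluggish.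

**Further compounds**

F1 | step 12 | methyl 2-[(1-hydroxy-3-methylbut-2-en-2-yl)oxy]-4,5-dimethoxybenzoate | COC(=O)c1cc(OC)c(OC)cc1OC(CO)=C(C)C
F2 | step 12 | methyl 2-[(1-bromo-3-methylbut-2-en-2-yl)oxy]-4,5-dimethoxybenzoate | COC(=O)c1cc(OC)c(OC)cc1OC(CBr)=C(C)C
F3 | step 12 | methyl 2-({6-[5-hydroxy-7-methoxy-2,2-dimethyl-8-(3-methylbut-2-en-1-yl)-2H-chromen-6-yl]-2-methyl-6-oxohex-2-en-3-yl}oxy)-4,5-dimethoxybenzoate | COC(=O)c1cc(OC)c(OC)cc1OC(CCC(=O)c1c(O)c2C=CC(C)(C)Oc2c(CC=C(C)C)c1OC)=C(C)C
F4 | step 13 | 2-acetoxychroman-4-one, acetate of hemiketal 18 (mixture of diastereomers) | COc1cc2c(cc1OC)C1(OC(C)=O)Oc3c4c(c(CC=C(C)C)c(OC)c3C(=O)C1CC(=C(C)C)O2)OC(C)(C)C=C4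
F5 | step 11 | 2-[(1-{[tert-butyl(dimethyl)silyl]oxy}-3-methylbut-2-en-2-yl)oxy]-4,5-dimethoxybenzoic acid | OC(=O)c1cc(OC)c(OC)cc1OC(CO[Si](C)(C)C(C)(C)C)=C(C)C
F6 | step 11 | 6-acetyl-7-methoxy-2,2-dimethyl-8-(3-methylbut-2-en-1-yl)-2H-chromen-5-yl 2-[(1-{[tert-butyl(dimethyl)silyl]oxy}-3-methylbut-2-en-2-yl)oxy]-4,5-dimethoxybenzoate | CC(=O)c1c(OC(=O)c3cc(OC)c(OC)cc3OC(CO[Si](C)(C)C(C)(C)C)=C(C)C)c2C=CC(C)(C)Oc2c(CC=C(C)C)c1OC
F7 | step 11 | 6-acetyl-7-methoxy-2,2-dimethyl-8-(3-methylbut-2-en-1-yl)-2H-chromen-5-yl 2-[(1-hydroxy-3-methylbut-2-en-2-yl)oxy]-4,5-dimethoxybenzoate | CC(=O)c1c(OC(=O)c3cc(OC)c(OC)cc3OC(CO)=C(C)C)c2C=CC(C)(C)Oc2c(CC=C(C)C)c1OC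
F8 | step 11 | 6-acetyl-7-methoxy-2,2-dimethyl-8-(3-methylbut-2-en-1-yl)-2H-chromen-5-yl 2-({1-[(methoxycarbonyl)oxy]-3-methylbut-2-en-2-yl}oxy)-4,5-dimethoxybenzoate | CC(=O)c1c(OC(=O)c3cc(OC)c(OC)cc3OC(COC(=O)OC)=C(C)C)c2C=CC(C)(C)Oc2c(CC=C(C)C)c1OC
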